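The constants come from no measurement; no experiment stands behind them.

Zu.Ze is a way station in this flask: it forms from Zu and Ze, then passes on to Ry, so what to watch at the reading is what was made times what stayed.

Vy 20 mM; Ze 19.0 mM; time 15 h

1. how much Zu.Ze there is at 15 h, in percent of the Vy charged
2. concentration of Zu in solution at 1.5 h, in percent of saturation
3. the change that raises the amount of Zu.Ze at 15 h, in percent of the Vy charged most ("none" if none brings more than 2 percentage points) (Sunday's / Saturday's / Friday's / none)
4. amount of Zu.Ze at 15 h, in percent of the Vy charged, after Sunday's

- solid, in amounts per volume of the solution: Vy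
- at the start none of Vy is in solution
- Zu means what is dissolved; the solid is not counted in it
- run time (flask): 15 h

- Sunday's: doubling the dissolution coefficient of step 1, all else as stated
- Saturday's: doubling the amount of Ze, all else as stated
- Friday's: doubling the solubility in step 1, all else as stated

    Vy ⇌ Zu, rate k1*(cs1 - [Zu]) while solid is left; crystals form when [Zu] > cs1 (cs1 = 9.0 mM, k1 = 5.3 × 10⁻⁴ /s)
    Zu + Ze → Zu.Ze (k2 = 0.070 /M/s)
    Ze ⇌ Ul (K3 = 1.3, k3 = 2.7 × 10⁻⁴ /s)
    Vy → Eb (k4 = 3.3 × 10⁻⁸ /s)
    Zu.Ze ⇌ Ry (K5 = 28, k5 = 1.5 × 10⁻⁵ /s)

Three clocks form the table for the flask. Row one is coupling, with a half-life of Zu of 0.14 h at the charged Ze. Row two is delivery: the solid hands over at most 0.859 /h of the charge, so the whole takes at least 1.16 h, taken here as the birth time. Row three is the leak to Ry, with a relaxation half-life of 12.4 h.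

Row one against row two: coupling is faster than delivery at the start, so Zu.Ze should be born roughly as the solid delivers, though this comparison drifts as Ze falls. Row two against row three: even this shortest delivery time is short against the leak, but it is a lower bound, so a single birth date is a rough stand-in for births that can run later. The leak then runs for 13.8 h towards its equilibrium, which gives the keep fraction 48.0%, the share of Zu.Ze born at the birth time that is still Zu.Ze at the reading.

Ze, charged below Vy, is the limiting reagent, with a ceiling of 95.0%, so this reckoning gives 45.6%. Sunday's moves the birth time to 0.582 h, the keep fraction to 46.6% and the amount to 44.3%. Friday's doubles the same delivery rate, so it reckons alike. Saturday's lifts the ceiling, worth 2.4 percentage points, just over the margin, but its earlier births cost keep, so the reckoning commits narrowly to none.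

The forecast gives 48%, above this reckoning, with 63%, none and 47.5%, on the ground that “the earlier product then has longer to leak to Ry”.

The flask gives 47.8%, 62.7%, none and 46.8%. The changes bring −0.94 points for Sunday's, 0 points for Saturday's and −1.3 points for Friday's. Ze charged at 16.8 mM moves the amount of Zu.Ze by 5 points.

In the flask at 15 h, Zu.Ze holds 51.4% of Zu.Ze and Ry together, against the keep fraction of 48.0%, and coupling reaches the midpoint of its turnover at 1.45 h, later than the birth time. A neighbour charged with 50 mM of Vy holds Ze as in the recipe, so its ceiling falls to 38.0% of its Vy. Its birth time, for delivering the Ze equivalent, is 1.11 h, its keep fraction 47.8%, and its reckoned amount 18.2%. That neighbour reads Zu.Ze 19.3%, Ry 18.7% and Vy 43.9%, with 0.017% of its Ze left.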